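The meeting took the easy step first: the four species read in the earlier runs add up to the charge of first end groups, 99.6% at 0.200 min in the midnight run, so the percentages were treated as one conserved count.

| flask | first end groups | second end groups | remark | time |
|---|---|---|---|---|
| midnight | 0.40 M | 0.72 M | run made earlier |  |
| dawn | 0.60 M | 0.72 M | run made earlier |  |
| south-west | 0.80 M | 0.720 M |  | 4.0 min |
| south | 0.80 M | 0.720 M |  | 25 min |
| south-east | 0.80 M | 0.720 M |  | 10 min |

| run | time / min | links / % | isomer of the product / % | first end groups / % | rings / % |
|---|---|---|---|---|---|
| midnight | 0.200 | 10.8 | 0.6 | 81.3 | 6.9 |
| midnight | 0.333 | 14.4 | 1.3 | 72.4 | 11.0 |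
| midnight | 0.417 | 17.1 | 2.5 | 68.2 | 13.7 |
| midnight | 0.667 | 21.6 | 4.4 | 55.8 | 18.6 |
| midnight | 1.00 | 22.3 | 11.0 | 44.0 | 25.9 |
| midnight | 1.50 | 21.6 | 14.4 | 30.9 | 32.2 |
| midnight | 2.50 | 15.9 | 23.4 | 18.2 | 40.9 |
| dawn | 0.333 | 14.1 | 2.7 | 73.9 | 10.8 |
| dawn | 0.667 | 19.3 | 4.6 | 57.3 | 19.0 |
| dawn | 1.00 | 21.2 | 8.5 | 45.9 | 26.0 |
| dawn | 1.33 | 20.5 | 12.2 | 37.5 | 30.9 |
| dawn | 1.50 | 18.7 | 14.2 | 34.0 | 32.2 |
| dawn | 2.00 | 15.7 | 18.3 | 27.6 | 38.7 |
| dawn | 2.50 | 14.1 | 20.9 | 21.5 | 43.6 |

(standard deviation of a reading: 0.5 percentage points)

- the earlier runs were read with a standard deviation of 0.5 percentage points

- which of these there is most of at the end, counted by the first end groups in it, south-west (first end groups / links / rings / isomer of the product)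
- which of these there is most of at the end, counted by the first end groups in it, south (first end groups / links / rings / isomer of the product)
- which of these there is most of at the end, counted by the first end groups in it, south-east (first end groups / links / rings / isomer of the product)
- how much there is at the end of the one of these that leads, in percent of the first end groups charged: south-west
- how much there is at the end of the one of these that leads, in percent of the first end groups charged: south
- how much there is at the end of the one of these that leads, in percent of the first end groups charged: south-east

The first speaker proposed that each first end group that leaves takes one second end group with it, into rings as well as into links. The second speaker objected that the earlier runs carry no readings of second end groups, so this remains an assumption, and it was adopted as such. The chair called the ratio of the charges, 90.0%, the ceiling: the share of the first end groups charged that can be used while second end groups, the limiting reagent in south-west, south and south-east, last. First end groups should therefore stop at 10.0% in a flask that runs that far.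

For the other end of the path, the second speaker read the share of rings among the first end groups used at the last readings: 50.0% in the midnight run and 55.5% in the dawn run. The share reads larger in the dawn run, which was charged with fewer second end groups per first end group. Rings also lead at those readings in both runs.

My own reckoning, entered in the minutes, joins the two ends: in south and south-east, rings should lead and stand between 50.0%, the dawn share applied to the ceiling, and the ceiling. For south-west, at 4.0 min, it claims rings in the lead and nothing tighter than the ceiling.

The forecast puts rings first at 54% in south-west, 68% in south and 66% in south-east, and says: “The main uncertainty is whether ring formation consumes second end groups.”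

South-west gives rings at 56.8%, south rings at 75.8%, and south-east rings at 67.0%.

    first end groups + second end groups ⇌ links (K = 3.40 L mol⁻¹, k = 0.0150 L mol⁻¹ s⁻¹)
    first end groups + second end groups → rings, rate k2*[first end groups] as long as [second end groups] is above zero (k = 0.00640 s⁻¹)
    links ⇌ isomer of the product (K = 5.20, k = 0.00990 s⁻¹)

South-east ends with first end groups at 10.0%, the residue of the ceiling, and second end groups at 0%. In the neighbour of south-east charged with 0.32 M of first end groups, at 2.25 equiv of second end groups, first end groups stand at 2.3% at 10.0 min and 57% of the second end groups remain. South-east's rings stand 23 points under the ceiling, and isomer of the product at 20.2% and links at 2.80% hold that amount. In south-east, links and isomer of the product relax by their own step, both ways together, with a half-life of 0.979 min, much shorter than the 10 min of the flask, and at 10.0 min links are made at 0.865 of the rate at which they are used up, each step taken net. Left for 100 min, south-east holds rings at 88.7%.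

The readings are calculated for substances that don't exist; noise was put on by code.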